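The runs are simulated with made-up constants; the scatter is artificial.

- E is the species to follow in these flasks, and the questions are these:

- part of the E that has reacted at the end, south-west
- part of the E that has reacted at the end, north
- part of the E that has reacted at the end, north-west
- what raising the equivalents of J from its lowest to its highest value here does to the part of the E that has reacted (changes below 5 percentage points count as none) (it rises / no change / it falls)

| flask | E | J | remark | time |
|---|---|---|---|---|
| amber | 0.041 M | 0.99 equiv | run made earlier |  |
| south-west | 0.041 M | 1.60 equiv |  | 40 h |
| north | 0.041 M | 1.20 equiv |  | 40 h |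
| north-west | 0.041 M | 2.00 equiv |  | 40 h |

- amber (time / h: E / %, X / %): 2.50: 68.0, 27.8; 4.00: 58.9, 35.4; 6.00: 50.1, 41.6; 10.0: 39.0, 48.4; 15.0: 31.9, 52.1; 30.0: 21.9, 56.2

(readings scatter by 0.5 percentage points)

- a reading or a percentage of X counts all its forms, free or not
- what has gone from E into another species counts as reacted, even if it can come back

- Count turnovers. For equal charges of E and J, a second-order run gives the turnover count (dimensionless time) N = 1/E − 1, with E as a fraction of its charge. Amber, taken as equimolar, has delivered N = 3.57 by 30.0 h.
- Hold that against the early pace. The first reading gives 0.188 h⁻¹, which predicts 5.64 by then, so amber's pace fell during the run.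
- Set the ceiling. With M equivalents of J, the E left is (M − 1)/(M·exp((M − 1)N) − 1). Spend amber's N in each flask, on my own assumption that a flask with more J slows sooner by the clock. My estimated ceiling on the reacted part is then 86.2% in north, 95.2% in south-west and 98.6% in north-west.
- Set the floor. Amber itself reached 78.1%. Its late pace of 0.0954 h⁻¹, carried to 40 h, lifts that to 81.9%.
- Place the forecast: 83.5% in north, 87% in south-west and 90% in north-west, each between floor and ceiling. Its verdict on raising J is it rises, in its words “So more J drives more E to react”.
- The flasks give 85.4% in north, 90.8% in south-west and 94.8% in north-west, each under its ceiling. The verdict on raising J is it rises, by 9.5 percentage points across the series, and the main reason is the difference in equivalents of J.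

    E + J → L + X (k = 0.0830 L mol⁻¹ min⁻¹)
    J + L ⇌ Z, settled at all times (K = 36000 L mol⁻¹)
    G ⇌ X, rate k3*(cs3 - [X]) while solid is left; crystals form when [X] > cs3 (solubility = 25.0 mM, k = 0.0140 min⁻¹)
    J ⇌ D (K = 0.950, k = 2.20 × 10⁻⁴ min⁻¹)
    E + L ⇌ Q, settled at all times (K = 4500 L mol⁻¹)

- Watch free J, not the clock. Part of north's stall is L taking J into Z: without that binding, north reaches 98.5% instead of 85.4%. North ends with 3.42% of its J free and Z at 0.0184 M.
- Carry N to the neighbour flask, which is north at 0.10 M of E with the same equivalents. The count scales with concentration to 8.70, so the ceiling is 96.6%. The flask gives 92.7%.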